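The readings are calculated from invented constants; noise was put on by code.

Follow one molecule of starting material through the elm flask and ask, fork by fork, what its chances are of ending as target by 8.5 min.

| flask | starting material | reagent | time |
|---|---|---|---|
| larch | 0.150 M | 0.450 M |  |
| alder | 0.150 M | 1.40 M |  |
| ash | 0.300 M | 0.450 M |  |
| elm | 0.450 M | 1.40 M | 8.5 min |

- larch run (time / min: [target] / M): 0.34: 0.0042; 0.54: 0.0070; 0.85: 0.0110; 1.4: 0.0161; 2.1: 0.0232; 3.4: 0.0326; 5.4: 0.0426; 8.5: 0.0485
- alder run (time / min: [target] / M): 0.34: 0.0138; 0.54: 0.0214; 0.85: 0.0308; 1.4: 0.0460; 2.1: 0.0624; 3.4: 0.0799; 5.4: 0.0923; 8.5: 0.0960
- ash run (time / min: [target] / M): 0.34: 0.0075; 0.54: 0.0114; 0.85: 0.0167; 1.4: 0.0249; 2.1: 0.0356; 3.4: 0.0520; 5.4: 0.0690; 8.5: 0.0836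

(scatter of a reading: 4 × 10⁻⁴ M)

- Overall: starting material + reagent -> target.
- Constant volume, constant temperature.
- The analysis sees a species whether free or bound.
- "The second partner" is reagent.
- An order is taken over about fifteen percent of the charge, up and down.

- apparent order in [starting material] of the starting rate, round the charge of the larch run (the rate where two percent of its starting material have turned into target) (one fixed amount of target, the same in the runs compared)
- apparent order in [reagent] of the starting rate, round the charge of the larch run (the rate where two percent of its starting material have turned into target)
- target in the elm run at 8.5 min, as a share of the starting material charged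

Begin with the main step by itself, first order in [starting material] and in [reagent], with no way back. The early larch reading at 0.54 min gives a rate constant of 0.192 M⁻¹ min⁻¹. Holding [reagent] at its elm charge, the pseudo-first-order picture, a molecule in the elm flask has a chance of 89.8 % of turning by 8.5 min.

Now add what the early readings show. At 0.54 min, the ash run has made 1.63 times the target of the larch run on a doubled charge, an order in [starting material] of 0.704. The alder run has made 3.06 times as much, an order in [reagent] of 0.985. These two readings, averaged over wide steps in charge, are our answers for the orders.

Because the first order is below unity, a molecule turns more slowly in the fuller flask. The alder run gives 0.264 min⁻¹ per molecule, and the elm run, at the same [reagent], gets 0.191 min⁻¹. The chance by 8.5 min falls to 80.2 %.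

Last, add the stopping. The alder run moves from 0.0923 M to 0.0960 M over its final readings, on a charge of 0.150 M, so it slows short of that charge, and we treat this as another exit for a molecule, whose nature the readings leave open. We carry the fork odds: target made divided by starting material not turned into target, at a stated time. These odds rise with time, from 0.101 at 0.34 min in the alder run, so we compare them at one time, 8.5 min.

The alder run reads 1.78 at 8.5 min. We assume the other exit is the same in the elm run and take the odds at that time to scale with the rate per molecule, which gives 1.28. Our share for the elm run is 56.2 %.

The forecast, holding that “All three fit one equilibrium”, gives orders of 0.77 and 1.02 and a share of 58 %, and our share is lower than that.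

The elm run gives 57.7 % at 8.5 min, which is fork odds of 1.36 against our 1.28.

    starting material + reagent ⇌ target (0.4122 M⁻¹ min⁻¹, 0.06000 min⁻¹)
    2 starting material ⇌ idle substrate dimer, settled at all times (7.500 M⁻¹)
    starting material → decomposed substrate (0.1812 min⁻¹)

The apparent order in [starting material] comes out at 0.70, beside our reading of 0.704, and that in [reagent] at 1.0, beside our reading of 0.985. For the ash run, the alder odds of 1.78, scaled by the ratio of rates per molecule, 1.6 over 3.2 and then over the doubled charge, give 0.442, and the last ash reading gives 0.386.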